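## Retrosynthetic overview

1. The target is the erythro-(7R,8S) 8-O-4′ neolignan; the last step only frees the syringyl phenol from a TIPS ether.
2. The C7 carbinol comes from the (8S)-α-aryloxy ketone by chelation-controlled reduction, because the aldol delivers the threo (7S,8S) relationship and C7 must be corrected by oxidation/reduction.
3. The C9 methyl comes from the imide carbonyl of the aldol adduct (LiBH4, then TsCl, then LiAlH4).
4. Key C7–C8 bond: Evans syn boron aldol of an (R)-oxazolidinone aryloxyacetyl imide with TIPS-protected syringaldehyde, which fixes C8.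
5. The imide comes from (E)-4-propenylsyringol (by isomerisation of methoxyeugenol), ethyl bromoacetate and the auxiliary; no ring is formed, both arenes are bought.

Notation and assumption: C7 = carbinol carbon, C8 = aryloxy-bearing carbon, C9 = methyl; "ArO" = 2,6-dimethoxy-4-[(E)-prop-1-enyl]phenoxy, "Ar′" = 3,5-dimethoxy-4-(triisopropylsilyloxy)phenyl; Zn(BH4)2 is used as a separately prepared Et2O stock solution.

## Route

Step 1
Reactants: 1 syringaldehyde (4-hydroxy-3,5-dimethoxybenzaldehyde)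
Product: 2 3,5-dimethoxy-4-(triisopropylsilyloxy)benzaldehyde
Conditions: TIPSCl, imidazole, DMF, rt
Reagents that add atoms: triisopropylsilyl chloride, CC(C)[Si](Cl)(C(C)C)C(C)C
Why: Imidazole-mediated O-silylation of the phenol gives an aryl TIPS ether that survives the boron enolate, hydride and oxidation steps and is later removed by fluoride without touching the alkene.

Step 2
Reactants: 3 4-allyl-2,6-dimethoxyphenol (methoxyeugenol)
Product: 4 2,6-dimethoxy-4-[(E)-prop-1-enyl]phenol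
Conditions: RuHCl(CO)(PPh3)3 (1 mol %), toluene, 80 °C
Reagents that add atoms: none
Why: Ru–H catalysed alkene isomerisation (hydrometalation/β-hydride elimination) moves the double bond into conjugation and gives the thermodynamically favoured E-propenylarene (expected E:Z ≥ 95:5, residual Z purged when acid 7 is recrystallised).

Step 3
Reactants: 4 2,6-dimethoxy-4-[(E)-prop-1-enyl]phenol; 5 ethyl bromoacetate
Product: 6 ethyl 2-ArO-acetate
Conditions: K2CO3, acetone, reflux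
Reagents that add atoms: none
Why: Williamson ether synthesis, an SN2 displacement of an activated primary bromide by the phenoxide, which tolerates the two ortho methoxy groups.

Step 4
Reactants: 6 ethyl 2-ArO-acetate
Product: 7 2-ArO-acetic acid
Conditions: LiOH·H2O, THF/H2O, rt; then 1 M HCl to pH 3, 0 °C; recrystallise (EtOAc/hexane)
Reagents that add atoms: lithium hydroxide, [Li+].[OH-]
Why: Ester saponification is unproblematic here, and the crystalline acid allows the geometric purity of the propenyl group to be upgraded.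

Step 5
Reactants: 7 2-ArO-acetic acid; 8 (R)-4-benzyloxazolidin-2-one
Product: 10 (R)-4-benzyl-3-(2-ArO-acetyl)oxazolidin-2-one, via mixed pivalic anhydride 9 (not isolated)
Conditions: PivCl, Et3N, THF, −20 °C; then 8, LiCl, −20 °C → rt
Reagents that add atoms: pivaloyl chloride, CC(C)(C)C(Cl)=O (its acyl group is carried only in 9)
Why: N-acylation of the oxazolidinone through the mixed anhydride occurs at the unhindered aryloxyacetyl carbonyl under mild, non-acidic conditions that leave the propenyl group and the auxiliary stereocentre untouched.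

Step 6
Reactants: 10 (R)-4-benzyl-3-(2-ArO-acetyl)oxazolidin-2-one; 2 3,5-dimethoxy-4-(triisopropylsilyloxy)benzaldehyde
Product: 13 (R)-4-benzyl-3-[(2R,3S)-2-ArO-3-hydroxy-3-Ar′-propanoyl]oxazolidin-2-one, via Z-boron enolate 11 (not isolated), via boron aldolate 12 (not isolated)
Conditions: iPr2NEt, Bu2BOTf, CH2Cl2, −78 → 0 °C; then 2, −78 → 0 °C; pH 7 buffer, MeOH, 30 % H2O2, 0 °C
Reagents that add atoms: dibutylboron triflate, CCCCB(CCCC)OS(=O)(=O)C(F)(F)F (its Bu2B group is carried only in 11 and 12)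
Why: Evans syn aldol in which the Z-boron enolate reacts through a Zimmerman–Traxler chair on the face opposite the benzyl group of the (R)-auxiliary, setting C8 in its final absolute sense (2R here, 8S once C9 is reduced) and C7 as S (syn, i.e. threo).

Step 7
Reactants: 13 (R)-4-benzyl-3-[(2R,3S)-2-ArO-3-hydroxy-3-Ar′-propanoyl]oxazolidin-2-one
Product: 14 (1S,2S)-1-Ar′-2-ArO-propane-1,3-diol
Conditions: LiBH4, H2O (1 equiv), THF, 0 °C
Reagents that add atoms: none
Why: Reductive cleavage of the N-acyloxazolidinone by LiBH4 attacks the exocyclic carbonyl, releasing the auxiliary and the primary alcohol without touching either stereocentre, the alkene or the silyl ether.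

Step 8
Reactants: 14 (1S,2S)-1-Ar′-2-ArO-propane-1,3-diol
Product: 15 (2S,3S)-2-ArO-3-hydroxy-3-Ar′-propyl 4-methylbenzenesulfonate
Conditions: TsCl (1.15 equiv), pyridine, 0 → 4 °C
Reagents that add atoms: p-toluenesulfonyl chloride, Cc1ccc(cc1)S(Cl)(=O)=O
Why: Selective sulfonylation, since the primary hydroxyl reacts far faster than the hindered secondary benzylic one.

Step 9
Reactants: 15 (2S,3S)-2-ArO-3-hydroxy-3-Ar′-propyl 4-methylbenzenesulfonate
Product: 16 (1S,2S)-1-Ar′-2-ArO-propan-1-ol (threo)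
Conditions: LiAlH4, THF, 0 °C → rt
Reagents that add atoms: none
Why: SN2 hydride displacement of the primary tosylate converts C9 into the methyl group, and LiAlH4 leaves the styrenyl alkene and the aryl TIPS ether alone.

Step 10
Reactants: 16 (1S,2S)-1-Ar′-2-ArO-propan-1-ol
Product: 17 (S)-1-Ar′-2-ArO-propan-1-one
Conditions: Dess–Martin periodinane, pyridine, CH2Cl2, 0 °C → rt (used crude)
Reagents that add atoms: none
Why: Dess–Martin oxidation removes the wrongly configured C7 carbinol under near-neutral conditions that do not enolise the C8 stereocentre.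

Step 11
Reactants: 17 (S)-1-Ar′-2-ArO-propan-1-one
Product: 18 (1R,2S)-1-Ar′-2-ArO-propan-1-ol (erythro)
Conditions: Zn(BH4)2, Et2O, −20 °C; sat. NH4Cl
Reagents that add atoms: none
Why: Chelation-controlled (Cram-chelate) reduction, in which Zn bridges the carbonyl and the aryl ether oxygen so that hydride enters anti to the C8 methyl, setting C7 as R (anti/erythro); the minor threo isomer is removed by chromatography.

Step 12
Reactants: 18 (1R,2S)-1-Ar′-2-ArO-propan-1-ol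
Product: 19 (1R,2S)-1-(4-hydroxy-3,5-dimethoxyphenyl)-2-ArO-propan-1-ol (target)
Conditions: TBAF, AcOH, THF, 0 °C
Reagents that add atoms: none
Why: Fluoride-mediated desilylation of the aryl TIPS ether under buffered conditions frees the phenol without affecting the benzylic carbinol, the aryl ether or the E-alkene.

## Compound list

1 | syringaldehyde (4-hydroxy-3,5-dimethoxybenzaldehyde) | COc1cc(C=O)cc(OC)c1O | starting material
2 | 3,5-dimethoxy-4-(triisopropylsilyloxy)benzaldehyde | COc1cc(C=O)cc(OC)c1O[Si](C(C)C)(C(C)C)C(C)C | intermediate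
3 | 4-allyl-2,6-dimethoxyphenol (methoxyeugenol) | C=CCc1cc(OC)c(O)c(OC)c1 | starting material
4 | 2,6-dimethoxy-4-[(E)-prop-1-enyl]phenol | C/C=C/c1cc(OC)c(O)c(OC)c1 | intermediate
5 | ethyl bromoacetate | CCOC(=O)CBr | starting material
6 | ethyl 2-{2,6-dimethoxy-4-[(E)-prop-1-enyl]phenoxy}acetate | CCOC(=O)COc1c(OC)cc(/C=C/C)cc1OC | intermediate
7 | 2-{2,6-dimethoxy-4-[(E)-prop-1-enyl]phenoxy}acetic acid | OC(=O)COc1c(OC)cc(/C=C/C)cc1OC | intermediate
8 | (R)-4-benzyloxazolidin-2-one | O=C1N[C@H](Cc2ccccc2)CO1 | starting material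
9 | 2-{2,6-dimethoxy-4-[(E)-prop-1-enyl]phenoxy}acetic pivalic anhydride | CC(C)(C)C(=O)OC(=O)COc1c(OC)cc(/C=C/C)cc1OC | intermediate
10 | (R)-4-benzyl-3-(2-{2,6-dimethoxy-4-[(E)-prop-1-enyl]phenoxy}acetyl)oxazolidin-2-one | O=C(COc1c(OC)cc(/C=C/C)cc1OC)N1C(=O)OC[C@H]1Cc1ccccc1 | intermediate
11 | dibutylboron (Z)-enolate of imide 10 | CCCCB(CCCC)O/C(=C\Oc1c(OC)cc(/C=C/C)cc1OC)N1C(=O)OC[C@H]1Cc1ccccc1 | intermediate
12 | O-dibutylboryl aldolate of 13 | CCCCB(CCCC)O[C@H]([C@@H](Oc1c(OC)cc(/C=C/C)cc1OC)C(=O)N1C(=O)OC[C@H]1Cc1ccccc1)c1cc(OC)c(O[Si](C(C)C)(C(C)C)C(C)C)c(OC)c1 | intermediate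
13 | (R)-4-benzyl-3-[(2R,3S)-2-{2,6-dimethoxy-4-[(E)-prop-1-enyl]phenoxy}-3-hydroxy-3-(3,5-dimethoxy-4-triisopropylsilyloxyphenyl)propanoyl]oxazolidin-2-one | O=C(N1C(=O)OC[C@H]1Cc1ccccc1)[C@H](Oc1c(OC)cc(/C=C/C)cc1OC)[C@@H](O)c1cc(OC)c(O[Si](C(C)C)(C(C)C)C(C)C)c(OC)c1 | intermediate
14 | (1S,2S)-1-(3,5-dimethoxy-4-triisopropylsilyloxyphenyl)-2-{2,6-dimethoxy-4-[(E)-prop-1-enyl]phenoxy}propane-1,3-diol | OC[C@H](Oc1c(OC)cc(/C=C/C)cc1OC)[C@@H](O)c1cc(OC)c(O[Si](C(C)C)(C(C)C)C(C)C)c(OC)c1 | intermediate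
15 | (2S,3S)-2-{2,6-dimethoxy-4-[(E)-prop-1-enyl]phenoxy}-3-hydroxy-3-(3,5-dimethoxy-4-triisopropylsilyloxyphenyl)propyl 4-methylbenzenesulfonate | Cc1ccc(cc1)S(=O)(=O)OC[C@H](Oc1c(OC)cc(/C=C/C)cc1OC)[C@@H](O)c1cc(OC)c(O[Si](C(C)C)(C(C)C)C(C)C)c(OC)c1 | intermediate
16 | (1S,2S)-1-(3,5-dimethoxy-4-triisopropylsilyloxyphenyl)-2-{2,6-dimethoxy-4-[(E)-prop-1-enyl]phenoxy}propan-1-ol (threo) | C[C@H](Oc1c(OC)cc(/C=C/C)cc1OC)[C@@H](O)c1cc(OC)c(O[Si](C(C)C)(C(C)C)C(C)C)c(OC)c1 | intermediate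
17 | (S)-1-(3,5-dimethoxy-4-triisopropylsilyloxyphenyl)-2-{2,6-dimethoxy-4-[(E)-prop-1-enyl]phenoxy}propan-1-one | C[C@H](Oc1c(OC)cc(/C=C/C)cc1OC)C(=O)c1cc(OC)c(O[Si](C(C)C)(C(C)C)C(C)C)c(OC)c1 | intermediate
18 | (1R,2S)-1-(3,5-dimethoxy-4-triisopropylsilyloxyphenyl)-2-{2,6-dimethoxy-4-[(E)-prop-1-enyl]phenoxy}propan-1-ol (erythro) | C[C@H](Oc1c(OC)cc(/C=C/C)cc1OC)[C@H](O)c1cc(OC)c(O[Si](C(C)C)(C(C)C)C(C)C)c(OC)c1 | intermediate
19 | (1R,2S)-1-(4-hydroxy-3,5-dimethoxyphenyl)-2-{2,6-dimethoxy-4-[(E)-prop-1-enyl]phenoxy}propan-1-ol | C/C=C/c1cc(OC)c(O[C@@H](C)[C@H](O)c2cc(OC)c(O)c(OC)c2)c(OC)c1 | target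

## Summary and risk

Total step count: 12. Longest linear sequence: 11 steps (3 → 19, steps 2–12); the aldehyde branch (1 → 2) adds one step.

Steps most likely to fail, each with a fallback:

Step 11 (diastereoselectivity of the chelation-controlled reduction, with possible erosion at C8 in ketone 17). The fallback sets out from threo alcohol 16 and bypasses the ketone. A Mitsunobu reaction (4-nitrobenzoic acid, PPh3, DIAD, toluene, −20 → 0 °C) inverts C7 to give (1R,2S)-1-(3,5-dimethoxy-4-triisopropylsilyloxyphenyl)-2-{2,6-dimethoxy-4-[(E)-prop-1-enyl]phenoxy}propyl 4-nitrobenzoate F7. Brief methanolysis (K2CO3, MeOH, 0 °C) then returns to the route at erythro alcohol 18.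

Step 6 (boron aldol of the hindered aryloxyacetyl imide gives poor conversion or selectivity). The fallback sets out from acid 7 and changes auxiliary and enolate metal. Coupling with (R)-4-benzylthiazolidine-2-thione (EDC·HCl, DMAP, CH2Cl2) gives (R)-4-benzyl-3-(2-{2,6-dimethoxy-4-[(E)-prop-1-enyl]phenoxy}acetyl)thiazolidine-2-thione F1. Soft enolisation with TiCl4/iPr2NEt/NMP (CH2Cl2, −78 °C) and addition to aldehyde 2 gives the Evans-syn adduct (R)-4-benzyl-3-[(2R,3S)-2-{2,6-dimethoxy-4-[(E)-prop-1-enyl]phenoxy}-3-hydroxy-3-(3,5-dimethoxy-4-triisopropylsilyloxyphenyl)propanoyl]thiazolidine-2-thione F2. NaBH4 (THF/EtOH, 0 °C) displaces the thione auxiliary directly, coming back to the route at diol 14.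

Step 9 (hydride displacement of the tosylate next to a free benzylic alkoxide, with a risk of oxetane formation or Grob-type fragmentation). The fallback sets out from aldol adduct 13 and masks the C7 hydroxyl before C9 is reduced:
- TESOTf/2,6-lutidine (CH2Cl2, −78 °C) gives (R)-4-benzyl-3-[(2R,3S)-2-{2,6-dimethoxy-4-[(E)-prop-1-enyl]phenoxy}-3-(triethylsilyloxy)-3-(3,5-dimethoxy-4-triisopropylsilyloxyphenyl)propanoyl]oxazolidin-2-one F3.
- LiBH4 (THF, 0 °C) gives (2S,3S)-2-{2,6-dimethoxy-4-[(E)-prop-1-enyl]phenoxy}-3-(triethylsilyloxy)-3-(3,5-dimethoxy-4-triisopropylsilyloxyphenyl)propan-1-ol F4.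
- TsCl/Et3N/DMAP gives (2S,3S)-2-{2,6-dimethoxy-4-[(E)-prop-1-enyl]phenoxy}-3-(triethylsilyloxy)-3-(3,5-dimethoxy-4-triisopropylsilyloxyphenyl)propyl 4-methylbenzenesulfonate F5.
- LiBHEt3 (THF, 0 °C) gives triethyl{(1S,2S)-1-(3,5-dimethoxy-4-triisopropylsilyloxyphenyl)-2-{2,6-dimethoxy-4-[(E)-prop-1-enyl]phenoxy}propoxy}silane F6.
- AcOH/THF/H2O (rt) removes the alkyl TES group while the aryl TIPS ether stays, coming back to the route at alcohol 16. Any C7 epimerisation here is harmless because C7 is oxidised in step 10.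

## Further compounds

F1 | step 6 | (R)-4-benzyl-3-(2-{2,6-dimethoxy-4-[(E)-prop-1-enyl]phenoxy}acetyl)thiazolidine-2-thione | C/C=C/c1cc(OC)c(OCC(=O)N2C(=S)SC[C@H]2Cc2ccccc2)c(OC)c1
F2 | step 6 | (R)-4-benzyl-3-[(2R,3S)-2-{2,6-dimethoxy-4-[(E)-prop-1-enyl]phenoxy}-3-hydroxy-3-(3,5-dimethoxy-4-triisopropylsilyloxyphenyl)propanoyl]thiazolidine-2-thione | O=C(N1C(=S)SC[C@H]1Cc1ccccc1)[C@H](Oc1c(OC)cc(/C=C/C)cc1OC)[C@@H](O)c1cc(OC)c(O[Si](C(C)C)(C(C)C)C(C)C)c(OC)c1
F3 | step 9 | (R)-4-benzyl-3-[(2R,3S)-2-{2,6-dimethoxy-4-[(E)-prop-1-enyl]phenoxy}-3-(triethylsilyloxy)-3-(3,5-dimethoxy-4-triisopropylsilyloxyphenyl)propanoyl]oxazolidin-2-one | O=C(N1C(=O)OC[C@H]1Cc1ccccc1)[C@H](Oc1c(OC)cc(/C=C/C)cc1OC)[C@@H](O[Si](CC)(CC)CC)c1cc(OC)c(O[Si](C(C)C)(C(C)C)C(C)C)c(OC)c1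
F4 | step 9 | (2S,3S)-2-{2,6-dimethoxy-4-[(E)-prop-1-enyl]phenoxy}-3-(triethylsilyloxy)-3-(3,5-dimethoxy-4-triisopropylsilyloxyphenyl)propan-1-ol | OC[C@H](Oc1c(OC)cc(/C=C/C)cc1OC)[C@@H](O[Si](CC)(CC)CC)c1cc(OC)c(O[Si](C(C)C)(C(C)C)C(C)C)c(OC)c1
F5 | step 9 | (2S,3S)-2-{2,6-dimethoxy-4-[(E)-prop-1-enyl]phenoxy}-3-(triethylsilyloxy)-3-(3,5-dimethoxy-4-triisopropylsilyloxyphenyl)propyl 4-methylbenzenesulfonate | Cc1ccc(cc1)S(=O)(=O)OC[C@H](Oc1c(OC)cc(/C=C/C)cc1OC)[C@@H](O[Si](CC)(CC)CC)c1cc(OC)c(O[Si](C(C)C)(C(C)C)C(C)C)c(OC)c1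
F6 | step 9 | triethyl{(1S,2S)-1-(3,5-dimethoxy-4-triisopropylsilyloxyphenyl)-2-{2,6-dimethoxy-4-[(E)-prop-1-enyl]phenoxy}propoxy}silane | C[C@H](Oc1c(OC)cc(/C=C/C)cc1OC)[C@@H](O[Si](CC)(CC)CC)c1cc(OC)c(O[Si](C(C)C)(C(C)C)C(C)C)c(OC)c1
F7 | step 11 | (1R,2S)-1-(3,5-dimethoxy-4-triisopropylsilyloxyphenyl)-2-{2,6-dimethoxy-4-[(E)-prop-1-enyl]phenoxy}propyl 4-nitrobenzoate | C[C@H](Oc1c(OC)cc(/C=C/C)cc1OC)[C@H](OC(=O)c1ccc(cc1)[N+](=O)[O-])c1cc(OC)c(O[Si](C(C)C)(C(C)C)C(C)C)c(OC)c1
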